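## Retrosynthetic overview

1. The chromone pyranone ring is formed last: disconnection at O1–C2 and C2–C3 leads to A-ring acetophenone 19 and benzodioxane aldehyde 17 (Claisen–Schmidt, then I2/DMSO), followed by global debenzylation.
2. The 1,4-dioxane ring is not closed as such. It arises from the seven-membered ring of the cis-3-hydroxy-3,4-dihydro-2H-1,5-benzodioxepine 12 by an O→O Smiles ring contraction (7→6): the C3 alkoxide adds ipso to C9a, the C9a–O1 bond breaks, and the expelled O1–C2H2 arm becomes the CH2OH group.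
3. Enabling feature: C9a (the future B-ring C4', carrying the O–CH2 arm) is para to the nitrile at C7 (a masked C1' aldehyde), so only its σ-adduct is stabilised. The C3–OH sits 1,2 to that arm (five-membered spiro adduct). C5a, which carries the O5–C4H(Ar) arm, is meta to the nitrile and stays untouched.
4. Both stereocentres are set one step earlier by transfer hydrogenation with dynamic kinetic resolution of racemic ketone 11; the contraction only carries them over (cis in the seven-membered ring corresponds to trans in the dioxane).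
5. Ketone 11 comes from 5-hydroxyvanillin by nitrile formation, para-selective O-alkylation, Rh-catalysed O–H insertion, Dieckmann closure and decarboxylation. Ring order: B-ring arene (bought), dioxepinone, dioxane (by contraction), pyranone.

Key step: step 9

Assumption: the (R,R)-configured Ru–TsDPEN catalyst is taken to deliver the (3R)-carbinol of 12 (the aryl-bearing α-carbon playing the role of the large group); if the sense proved opposite, the (S,S)-catalyst would be used with nothing else changed.

Benzodioxepines are numbered with O1 on the CH2 side (O1–C2H2–C3–C4(Ar)–O5).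

## Route

Step 1
Reactants: 1 3,4-dihydroxy-5-methoxybenzaldehyde (5-hydroxyvanillin)
Product: 3 3,4-dihydroxy-5-methoxybenzonitrile, via aldoxime 2 (not isolated)
Conditions: NH2OH·HCl (1.2 equiv), DMSO, 100 °C
Reagents that add atoms: hydroxylamine hydrochloride, Cl.NO
Why: One-pot oxime formation and thermal dehydration in DMSO is a standard aldehyde-to-nitrile conversion for hydroxybenzaldehydes; the nitrile serves as the para acceptor for step 9 and as a masked aldehyde.

Step 2
Reactants: 3 3,4-dihydroxy-5-methoxybenzonitrile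
Product: 4 tert-butyl 2-(4-cyano-2-hydroxy-6-methoxyphenoxy)acetate
Conditions: BrCH2CO2tBu (1.0 equiv), Li2CO3 (1.1 equiv), DMF, 45 °C
Reagents that add atoms: tert-butyl bromoacetate, CC(C)(C)OC(=O)CBr
Why: Williamson etherification in which the 4-OH para to the nitrile, being the more acidic phenol, is ionised selectively by one equivalent of weak base (as in 4-O-selective alkylation of 3,4-dihydroxybenzaldehydes), and the tert-butyl ester resists lactonisation onto the neighbouring free phenol.

Step 3
Reactants: 5 (4-hydroxy-3,5-dimethoxyphenyl)acetic acid (homosyringic acid)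
Product: 6 benzyl 2-[4-(benzyloxy)-3,5-dimethoxyphenyl]acetate
Conditions: BnBr (2.3 equiv), K2CO3, DMF, 60 °C
Reagents that add atoms: benzyl bromide, BrCc1ccccc1
Why: Double O-alkylation of carboxylate and hindered phenol with benzyl bromide under carbonate conditions is routine.

Step 4
Reactants: 6 benzyl 2-[4-(benzyloxy)-3,5-dimethoxyphenyl]acetate
Product: 7 benzyl 2-[4-(benzyloxy)-3,5-dimethoxyphenyl]-2-diazoacetate
Conditions: p-ABSA (1.3 equiv), DBU (1.5 equiv), MeCN, 0 °C to rt
Reagents that add atoms: 4-acetamidobenzenesulfonyl azide, CC(=O)Nc1ccc(cc1)S(=O)(=O)N=[N+]=[N-]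
Why: Regitz diazo transfer to an arylacetate gives the aryldiazoacetate under standard conditions.

Step 5
Reactants: 4 tert-butyl 2-(4-cyano-2-hydroxy-6-methoxyphenoxy)acetate; 7 benzyl 2-[4-(benzyloxy)-3,5-dimethoxyphenyl]-2-diazoacetate
Product: 8 benzyl 2-[4-(benzyloxy)-3,5-dimethoxyphenyl]-2-[2-(2-tert-butoxy-2-oxoethoxy)-5-cyano-3-methoxyphenoxy]acetate (racemic)
Conditions: Rh2(OAc)4 (1 mol %), CH2Cl2, rt, slow addition of 7
Reagents that add atoms: none
Why: Rhodium(II)-catalysed O–H insertion of a donor/acceptor carbenoid into the only free phenol forms the benzylic C–O bond chemoselectively; the new stereocentre is formed racemic on purpose because it is epimerised and reset in step 8.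

Step 6
Reactants: 8 the diester from step 5
Product: 9 tert-butyl 4-[4-(benzyloxy)-3,5-dimethoxyphenyl]-7-cyano-9-methoxy-3-oxo-3,4-dihydro-2H-1,5-benzodioxepine-2-carboxylate (stereoisomer and enol mixture, used as such)
Conditions: KOtBu (2.2 equiv), THF, 0 °C to rt; then AcOH
Reagents that add atoms: none
Why: Dieckmann condensation to a seven-membered β-keto ester follows the established route to 2H-1,5-benzodioxepin-3(4H)-ones; both condensation modes would give the same ring ketone after step 7, and the mode shown is the thermodynamic sink because only its product forms a stabilised β-keto ester enolate.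

Step 7
Reactants: 9 the β-keto tert-butyl ester
Product: 11 4-[4-(benzyloxy)-3,5-dimethoxyphenyl]-9-methoxy-3-oxo-3,4-dihydro-2H-1,5-benzodioxepine-7-carbonitrile (racemic), via β-keto acid 10 (not isolated)
Conditions: TFA–CH2Cl2 (1:4), rt; then toluene, 80 °C
Reagents that add atoms: none
Why: Acidolysis of the tert-butyl ester and thermal decarboxylation of the β-keto acid is standard, and the benzyl ethers, the nitrile and the benzylic aryl ether (α to a carbonyl, hence not prone to ionisation) tolerate TFA.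

Step 8
Reactants: 11 the racemic benzodioxepin-3-one
Product: 12 (3R,4R)-4-[4-(benzyloxy)-3,5-dimethoxyphenyl]-3-hydroxy-9-methoxy-3,4-dihydro-2H-1,5-benzodioxepine-7-carbonitrile (cis)
Conditions: RuCl[(R,R)-TsDPEN](p-cymene) (1 mol %), HCO2H–Et3N (5:2), EtOAc, 40 °C
Reagents that add atoms: none
Why: Noyori–Ikariya asymmetric transfer hydrogenation with dynamic kinetic resolution, as known for α-aryl cyclic ketones such as isoflavanones and 2-arylcycloalkanones: C4 (benzylic, α-aryloxy, α-keto) epimerises rapidly through the enol under Et3N, hydride is delivered anti to the C4 aryl group to give the cis alcohol, and the catalyst sets C3 and thereby selects the C4 epimer.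

Step 9
Reactants: 12 the cis-(3R,4R)-benzodioxepin-3-ol
Product: 15 (2R,3R)-2-[(benzyloxy)methyl]-3-[4-(benzyloxy)-3,5-dimethoxyphenyl]-8-methoxy-2,3-dihydro-1,4-benzodioxine-6-carbonitrile, via spiro Meisenheimer adduct 13 (not isolated), via rearranged potassium alkoxide 14 (not isolated)
Conditions: KHMDS (1.15 equiv), THF–DMSO (4:1), 0 to 45 °C; then BnBr (1.3 equiv), Bu4NI (cat.), rt
Reagents that add atoms: benzyl bromide, BrCc1ccccc1
Why: Proposed new method: deprotonation gives the C3 alkoxide of 12, which lies 1,2 to the CH2–O–aryl arm and adds to the aryl carbon para to the nitrile (ipso attack, 5-exo-trig closure of a spiro-dioxolane) to give the Meisenheimer adduct 13; its collapse with loss of the primary alkoxide opens the seven-membered ring and leaves the six-membered 1,4-dioxane ring, closed by addition–elimination through the former hydroxyl oxygen, and the alkoxide 14 is then benzylated in the same flask. The closest known reaction type is the base-mediated O→O Smiles rearrangement of 2-(aryloxy)ethanols carrying nitro or other acceptor groups; new here is its use as a 7→6 ring contraction with a single para-cyano acceptor and an alkoxide leaving group on a di-ortho-oxygenated carbon. No stereocentre is formed or touched, since no bond at C3 or C4 of 12 is broken: the cis-(3R,4R) pair set in step 8 is carried over unchanged and, because the ring now runs through the former hydroxyl oxygen instead of the CH2 group, appears as the trans-(2R,3R) pair of 15. The selectivity needed is attack at the carbon bearing the O–CH2 arm and not at the one bearing the O–CH(Ar) arm; it is secured by the nitrile, which is para to the former (charge of the adduct delocalised onto C≡N) but meta to the latter. The direction of the equilibrium should be set by the six- over the seven-membered ring and the primary over the secondary alkoxide, and the benzylation makes the outcome irreversible.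

Step 10
Reactants: 15 the benzodioxane nitrile
Product: 17 (2R,3R)-2-[(benzyloxy)methyl]-3-[4-(benzyloxy)-3,5-dimethoxyphenyl]-8-methoxy-2,3-dihydro-1,4-benzodioxine-6-carbaldehyde, via iminoalane 16 (not isolated)
Conditions: DIBAL-H (1.3 equiv), CH2Cl2, −78 to −40 °C; then 1 M HCl, 0 °C
Reagents that add atoms: water, O
Why: DIBAL-H half-reduction of an aryl nitrile to the N-aluminio aldimine and hydrolysis to the aldehyde is standard, and ethers and the benzodioxane are inert at low temperature.

Step 11
Reactants: 18 1-(2,4,6-trihydroxyphenyl)ethan-1-one (phloroacetophenone)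
Product: 19 1-[2,4-bis(benzyloxy)-6-hydroxyphenyl]ethan-1-one
Conditions: BnBr (2.1 equiv), K2CO3, acetone, reflux
Reagents that add atoms: benzyl bromide, BrCc1ccccc1
Why: Selective O-benzylation leaves one ortho hydroxyl free because the hydroxyl hydrogen-bonded to the acetyl group is the least nucleophilic.

Step 12
Reactants: 17 the benzodioxane aldehyde; 19 1-[2,4-bis(benzyloxy)-6-hydroxyphenyl]ethan-1-one
Product: 20 (E)-1-[2,4-bis(benzyloxy)-6-hydroxyphenyl]-3-[(2R,3R)-2-[(benzyloxy)methyl]-3-[4-(benzyloxy)-3,5-dimethoxyphenyl]-8-methoxy-2,3-dihydro-1,4-benzodioxin-6-yl]prop-2-en-1-one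
Conditions: KOH (50 % aq.), EtOH–THF, rt
Reagents that add atoms: none
Why: Claisen–Schmidt aldol condensation of a 2'-hydroxyacetophenone with an aryl aldehyde gives the (E)-chalcone, and the dioxane stereocentres carry no acidic hydrogen and no free para-phenol, so they cannot epimerise.

Step 13
Reactants: 20 the chalcone
Product: 21 5,7-bis(benzyloxy)-2-[(2R,3R)-2-[(benzyloxy)methyl]-3-[4-(benzyloxy)-3,5-dimethoxyphenyl]-8-methoxy-2,3-dihydro-1,4-benzodioxin-6-yl]-4H-chromen-4-one
Conditions: I2 (10 mol %), DMSO, 120 °C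
Reagents that add atoms: none
Why: Iodine-catalysed oxidative cyclisation of a 2'-hydroxychalcone in DMSO (6-endo oxa-Michael addition and iodine-mediated dehydrogenation with DMSO as terminal oxidant) is the standard flavone synthesis and tolerates benzyl ethers.

Step 14
Reactants: 21 the tetrabenzyl flavone
Product: 22 palstatin, 5,7-dihydroxy-2-[(2R,3R)-3-(4-hydroxy-3,5-dimethoxyphenyl)-2-(hydroxymethyl)-8-methoxy-2,3-dihydro-1,4-benzodioxin-6-yl]-4H-chromen-4-one
Conditions: H2 (1 atm), 10 % Pd/C, THF–MeOH, rt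
Reagents that add atoms: none
Why: Catalytic hydrogenolysis removes the three aryl benzyl ethers and the alkyl benzyl ether, the reaction being stopped once they are gone because the flavone C2=C3 bond and the cyclic benzylic aryl ether are reduced much more slowly.

## Compound list

1 | 3,4-dihydroxy-5-methoxybenzaldehyde (5-hydroxyvanillin) | COc1cc(C=O)cc(O)c1O | starting material
2 | (E)-3,4-dihydroxy-5-methoxybenzaldehyde oxime | COc1cc(/C=N/O)cc(O)c1O | intermediate
3 | 3,4-dihydroxy-5-methoxybenzonitrile | COc1cc(C#N)cc(O)c1O | intermediate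
4 | tert-butyl 2-(4-cyano-2-hydroxy-6-methoxyphenoxy)acetate | COc1cc(C#N)cc(O)c1OCC(=O)OC(C)(C)C | intermediate
5 | (4-hydroxy-3,5-dimethoxyphenyl)acetic acid | COc1cc(CC(=O)O)cc(OC)c1O | starting material
6 | benzyl 2-[4-(benzyloxy)-3,5-dimethoxyphenyl]acetate | COc1cc(CC(=O)OCc2ccccc2)cc(OC)c1OCc1ccccc1 | intermediate
7 | benzyl 2-[4-(benzyloxy)-3,5-dimethoxyphenyl]-2-diazoacetate | COc1cc(C(=[N+]=[N-])C(=O)OCc2ccccc2)cc(OC)c1OCc1ccccc1 | intermediate
8 | benzyl 2-[4-(benzyloxy)-3,5-dimethoxyphenyl]-2-[2-(2-tert-butoxy-2-oxoethoxy)-5-cyano-3-methoxyphenoxy]acetate (racemate) | COc1cc(C#N)cc(OC(C(=O)OCc2ccccc2)c2cc(OC)c(OCc3ccccc3)c(OC)c2)c1OCC(=O)OC(C)(C)C | intermediate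
9 | tert-butyl 4-[4-(benzyloxy)-3,5-dimethoxyphenyl]-7-cyano-9-methoxy-3-oxo-3,4-dihydro-2H-1,5-benzodioxepine-2-carboxylate (mixture of stereoisomers) | COc1cc(C#N)cc2OC(c3cc(OC)c(OCc4ccccc4)c(OC)c3)C(=O)C(C(=O)OC(C)(C)C)Oc12 | intermediate
10 | 4-[4-(benzyloxy)-3,5-dimethoxyphenyl]-7-cyano-9-methoxy-3-oxo-3,4-dihydro-2H-1,5-benzodioxepine-2-carboxylic acid (mixture of stereoisomers) | COc1cc(C#N)cc2OC(c3cc(OC)c(OCc4ccccc4)c(OC)c3)C(=O)C(C(=O)O)Oc12 | intermediate
11 | 4-[4-(benzyloxy)-3,5-dimethoxyphenyl]-9-methoxy-3-oxo-3,4-dihydro-2H-1,5-benzodioxepine-7-carbonitrile (racemate) | COc1cc(C#N)cc2OC(c3cc(OC)c(OCc4ccccc4)c(OC)c3)C(=O)COc12 | intermediate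
12 | (3R,4R)-4-[4-(benzyloxy)-3,5-dimethoxyphenyl]-3-hydroxy-9-methoxy-3,4-dihydro-2H-1,5-benzodioxepine-7-carbonitrile | COc1cc(C#N)cc2O[C@H](c3cc(OC)c(OCc4ccccc4)c(OC)c3)[C@H](O)COc12 | intermediate
13 | potassium salt of the spiro Meisenheimer adduct (former C3–O bonded to the aryl carbon para to the nitrile, charge on the cyano-substituted cyclohexadienide) | COC1=CC(=C=[N-])C=C2O[C@H](c3cc(OC)c(OCc4ccccc4)c(OC)c3)[C@H]3CO[C@@]12O3.[K+] | intermediate
14 | potassium [(2R,3R)-3-[4-(benzyloxy)-3,5-dimethoxyphenyl]-6-cyano-8-methoxy-2,3-dihydro-1,4-benzodioxin-2-yl]methanolate | COc1cc(C#N)cc2O[C@H](c3cc(OC)c(OCc4ccccc4)c(OC)c3)[C@@H](C[O-])Oc12.[K+] | intermediate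
15 | (2R,3R)-2-[(benzyloxy)methyl]-3-[4-(benzyloxy)-3,5-dimethoxyphenyl]-8-methoxy-2,3-dihydro-1,4-benzodioxine-6-carbonitrile | COc1cc(C#N)cc2O[C@H](c3cc(OC)c(OCc4ccccc4)c(OC)c3)[C@@H](COCc3ccccc3)Oc12 | intermediate
16 | N-(diisobutylaluminio)aldimine of 17 | COc1cc(C=N[Al](CC(C)C)CC(C)C)cc2O[C@H](c3cc(OC)c(OCc4ccccc4)c(OC)c3)[C@@H](COCc3ccccc3)Oc12 | intermediate
17 | (2R,3R)-2-[(benzyloxy)methyl]-3-[4-(benzyloxy)-3,5-dimethoxyphenyl]-8-methoxy-2,3-dihydro-1,4-benzodioxine-6-carbaldehyde | COc1cc(C=O)cc2O[C@H](c3cc(OC)c(OCc4ccccc4)c(OC)c3)[C@@H](COCc3ccccc3)Oc12 | intermediate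
18 | 1-(2,4,6-trihydroxyphenyl)ethan-1-one | CC(=O)c1c(O)cc(O)cc1O | starting material
19 | 1-[2,4-bis(benzyloxy)-6-hydroxyphenyl]ethan-1-one | CC(=O)c1c(O)cc(OCc2ccccc2)cc1OCc1ccccc1 | intermediate
20 | (E)-1-[2,4-bis(benzyloxy)-6-hydroxyphenyl]-3-[(2R,3R)-2-[(benzyloxy)methyl]-3-[4-(benzyloxy)-3,5-dimethoxyphenyl]-8-methoxy-2,3-dihydro-1,4-benzodioxin-6-yl]prop-2-en-1-one | COc1cc(/C=C/C(=O)c3c(O)cc(OCc4ccccc4)cc3OCc3ccccc3)cc2O[C@H](c3cc(OC)c(OCc4ccccc4)c(OC)c3)[C@@H](COCc3ccccc3)Oc12 | intermediate
21 | 5,7-bis(benzyloxy)-2-[(2R,3R)-2-[(benzyloxy)methyl]-3-[4-(benzyloxy)-3,5-dimethoxyphenyl]-8-methoxy-2,3-dihydro-1,4-benzodioxin-6-yl]-4H-chromen-4-one | COc1cc(-c3cc(=O)c4c(OCc5ccccc5)cc(OCc5ccccc5)cc4o3)cc2O[C@H](c3cc(OC)c(OCc4ccccc4)c(OC)c3)[C@@H](COCc3ccccc3)Oc12 | intermediate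
22 | palstatin | COc1cc([C@H]2Oc3cc(-c4cc(=O)c5c(O)cc(O)cc5o4)cc(OC)c3O[C@@H]2CO)cc(OC)c1O | target

## Step count and risks

Total step count: 14. Longest linear sequence: 11 steps (1, 2, 5, 6, 7, 8, 9, 10, 12, 13, 14).

Steps most likely to fail:

**Step 9 (Smiles ring contraction).** The C3 alkoxide may not add at a useful rate to the hindered ipso carbon, which is activated by only one nitrile. Alternatively the equilibrium between seven- and six-membered alkoxides may be unfavourable, so that benzylation fixes the unrearranged skeleton.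

Fallback (known chemistry; the dioxane ring is closed directly by epoxide opening and Mitsunobu etherification; sets out from 3, returns at 15):
- 3 is allylated at the more acidic 4-OH (allyl bromide, Li2CO3, DMF) to 4-(allyloxy)-3-hydroxy-5-methoxybenzonitrile F1.
- Commercial (E)-sinapyl alcohol is benzylated at the phenol (BnBr, K2CO3, acetone) to (E)-3-[4-(benzyloxy)-3,5-dimethoxyphenyl]prop-2-en-1-ol F2.
- Sharpless epoxidation (Ti(OiPr)4, L-(+)-DET, TBHP, 4 Å MS, CH2Cl2, −20 °C) gives the (2S,3S)-epoxy alcohol F3.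
- Benzylation (NaH, BnBr, THF, 0 °C) gives the epoxide benzyl ether F4.
- The phenoxide of F1 (Cs2CO3, DMF, 80 °C) opens F4 at the benzylic carbon with inversion to give the (1R,2S)-hydroxy ether F5.
- Pd(PPh3)4/morpholine removes the allyl group to give phenol F6.
- Intramolecular Mitsunobu etherification (PPh3, DIAD, THF) closes the dioxane ring with inversion at the carbinol carbon and gives 15.

**Step 8 (transfer hydrogenation with dynamic kinetic resolution).** Enantiofacial discrimination may be poor because the carbonyl carries no aryl group. Epimerisation at C4 may also be too slow relative to reduction, which would erode enantio- and diastereoselectivity.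

Fallback (substrate-controlled reduction and enzymatic kinetic resolution; sets out from 11, returns at 12):
- NaBH4 (MeOH–THF, −20 °C) should add hydride anti to the aryl group and give the racemic cis alcohol F7.
- Lipase-catalysed acylation (Amano PS or CAL-B, vinyl acetate, MTBE) should, by the Kazlauskas rule, acylate the (3R,4R)-enantiomer to the acetate F8.
- F8 is separated from the unreacted (3S,4S)-alcohol, which is oxidised back to 11 (Dess–Martin periodinane) and recycled.
- Methanolysis of F8 (K2CO3, MeOH) gives 12.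

**Step 6 (Dieckmann closure).** The base turns the benzylic ester, which must act as the electrophile, into its own enolate, so ring closure may stall, or retro-Claisen cleavage and transesterification may prevail.

Fallback (polarity of the closure reversed so that the readily formed benzylic enolate is the nucleophile; sets out from 8, returns at 11):
- TFA–CH2Cl2 cleaves only the tert-butyl ester to give the acid F9.
- CDI (THF) gives the acyl imidazolide F10.
- DBU (or LiHMDS, −78 °C) triggers intramolecular C-acylation by the benzylic ester enolate to give the quaternary β-keto benzyl ester F11.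
- Krapcho dealkoxycarbonylation (LiCl, wet DMSO, 120 °C) gives 11.

## Further compounds

F1 | step 9 | 4-(allyloxy)-3-hydroxy-5-methoxybenzonitrile | COc1cc(C#N)cc(O)c1OCC=C
F2 | step 9 | (E)-3-[4-(benzyloxy)-3,5-dimethoxyphenyl]prop-2-en-1-ol | COc1cc(/C=C/CO)cc(OC)c1OCc1ccccc1
F3 | step 9 | [(2S,3S)-3-[4-(benzyloxy)-3,5-dimethoxyphenyl]oxiran-2-yl]methanol | COc1cc([C@@H]2O[C@H]2CO)cc(OC)c1OCc1ccccc1
F4 | step 9 | (2S,3S)-2-[(benzyloxy)methyl]-3-[4-(benzyloxy)-3,5-dimethoxyphenyl]oxirane | COc1cc([C@@H]2O[C@H]2COCc2ccccc2)cc(OC)c1OCc1ccccc1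
F5 | step 9 | 4-(allyloxy)-3-{[(1R,2S)-3-(benzyloxy)-1-[4-(benzyloxy)-3,5-dimethoxyphenyl]-2-hydroxypropyl]oxy}-5-methoxybenzonitrile | COc1cc(C#N)cc(O[C@H](c2cc(OC)c(OCc3ccccc3)c(OC)c2)[C@@H](O)COCc2ccccc2)c1OCC=C
F6 | step 9 | 3-{[(1R,2S)-3-(benzyloxy)-1-[4-(benzyloxy)-3,5-dimethoxyphenyl]-2-hydroxypropyl]oxy}-4-hydroxy-5-methoxybenzonitrile | COc1cc(C#N)cc(O[C@H](c2cc(OC)c(OCc3ccccc3)c(OC)c2)[C@@H](O)COCc2ccccc2)c1O
F7 | step 8 | cis-4-[4-(benzyloxy)-3,5-dimethoxyphenyl]-3-hydroxy-9-methoxy-3,4-dihydro-2H-1,5-benzodioxepine-7-carbonitrile, racemate of (3R,4R) and (3S,4S) | COc1cc(C#N)cc2O[C@H](c3cc(OC)c(OCc4ccccc4)c(OC)c3)[C@H](O)COc12.COc1cc(C#N)cc2O[C@@H](c3cc(OC)c(OCc4ccccc4)c(OC)c3)[C@@H](O)COc12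
F8 | step 8 | (3R,4R)-4-[4-(benzyloxy)-3,5-dimethoxyphenyl]-7-cyano-9-methoxy-3,4-dihydro-2H-1,5-benzodioxepin-3-yl acetate | COc1cc(C#N)cc2O[C@H](c3cc(OC)c(OCc4ccccc4)c(OC)c3)[C@H](OC(C)=O)COc12
F9 | step 6 | 2-{2-[2-(benzyloxy)-1-[4-(benzyloxy)-3,5-dimethoxyphenyl]-2-oxoethoxy]-4-cyano-6-methoxyphenoxy}acetic acid (racemate) | COc1cc(C#N)cc(OC(C(=O)OCc2ccccc2)c2cc(OC)c(OCc3ccccc3)c(OC)c2)c1OCC(=O)O
F10 | step 6 | acyl imidazolide of F9 (racemate) | COc1cc(C#N)cc(OC(C(=O)OCc2ccccc2)c2cc(OC)c(OCc3ccccc3)c(OC)c2)c1OCC(=O)n1ccnc1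
F11 | step 6 | benzyl 4-[4-(benzyloxy)-3,5-dimethoxyphenyl]-7-cyano-9-methoxy-3-oxo-3,4-dihydro-2H-1,5-benzodioxepine-4-carboxylate (racemate) | COc1cc(C#N)cc2OC(C(=O)OCc3ccccc3)(c3cc(OC)c(OCc4ccccc4)c(OC)c3)C(=O)COc12
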